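Take the turnover as the unit: one molecule of target per molecule of free catalyst charged, the count an enzyme's total turnover number makes.

| flask | starting material | protic impurity | free catalyst | remark | time |
|---|---|---|---|---|---|
| north-east | 1 M | 0.13 M | 0.66 mM | run made earlier |  |
| south-west | 1 M | 0.30 M | 0.66 mM | run made earlier |  |
| east | 0.50 M | 0.20 M | 0.66 mM | run made earlier |  |
| flask | 1.0 M | 0.200 M | 0.66 mM |  | 8.0 d |

| run | time / d | target / % |
|---|---|---|
| north-east | 0.125 | 36.7 |
| north-east | 0.250 | 41.1 |
| north-east | 0.625 | 42.2 |
| north-east | 1.67 | 41.6 |
| north-east | 3.00 | 40.7 |
| north-east | 8.00 | 38.1 |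
| south-west | 0.125 | 36.4 |
| south-west | 0.250 | 39.6 |
| south-west | 0.625 | 41.4 |
| south-west | 1.67 | 39.2 |
| south-west | 3.00 | 38.4 |
| south-west | 8.00 | 36.4 |
| east | 0.125 | 35.2 |
| east | 0.333 | 40.6 |
| east | 1.04 | 40.8 |
| east | 3.00 | 40.0 |
| east | 8.00 | 36.6 |

(standard deviation of a reading: 0.5 percentage points)



* when, up to 8.0 d, the flask holds most target
* the amount of target, in percent of the starting material charged, at that time

How many turnovers stand at the top reading of the north-east run? About 639.

And in the east run, with less [starting material]? About 309, so the north-east catalyst did twice the work, while the percentage barely moved, 42.2% against 40.8%.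

So do these two runs show a fixed count of turnovers? No. The count is higher in the run with more [starting material], though [protic impurity] differs between them too, 0.13 M against 0.20 M; such a rise is what a catalyst shows that works for a fixed span of time at a rate proportional to [starting material].

What carries over to the flask, then? The reach: minus the natural logarithm of the fraction not made into target, per [free catalyst] charged. The mean of the top readings of the north-east and south-west runs gives 820 M⁻¹.

But those runs differ in [protic impurity]. Yes, 0.13 M against 0.30 M, which bracket the flask's 0.200 M, and their top readings differ by 0.8 percentage points, with a scatter of 0.5 points on each reading.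

Your figure for the flask? A top of 41.8%, near 0.625 d as in the north-east run.

The forecast, judging that “Yield therefore seems to follow absolute impurity concentration rather than the impurity/starting-material ratio”, gives 41.3% (from 40.6% to 42%) at 0.5 d (from 0.3 d to 0.9 d). My figure stands above its number but inside its range.

The flask gives 41.4% at 0.468 d.

    starting material + free catalyst → free catalyst + target (k = 8.20 M⁻¹ min⁻¹)
    starting material → side product (k = 1.90 × 10⁻⁴ min⁻¹)
    target → over-reaction product (k = 1.10 × 10⁻⁵ min⁻¹)
    starting material + protic impurity → quenched substrate (k = 0.00450 M⁻¹ min⁻¹)
    free catalyst → spent catalyst (k = 0.00900 min⁻¹)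

At 0.468 d the flask holds 99.8% of its catalyst as spent catalyst and still 36.5% starting material. The loss of free catalyst to spent catalyst is the largest single effect on the top: the same flask without that step reaches 85.7%, not 41.4%. The reach gave 41.8% here against the computed 41.4%. For the neighbour charged with 0.0016 M of free catalyst, the same reach gives 73.1%; the computed top there is 71.3%.

Readings and results were generated by integration for an exercise; scatter was added.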